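**Retrosynthetic overview**
- Numbering used: aryl A–C7'H2–C8'H(–C9'H2–O–C9H2–)C8H–C7H(OH)–aryl B. The target is 7R,8R,8'R, with the two ring branches trans.
- The strategy rests on the C8–C8' bond between the two adjacent CH carbons of the tetrahydrofuran ring (C8' carries the C7' benzyl of aryl A, C8 carries the exocyclic carbinol carbon C7). C7 is placed inside a six-membered tetrahydropyran-4-one as its carbonyl carbon and leaves the ring when C8' shifts from C7 to a diazo carbon C8 with loss of N2 (Wolff ring contraction).
- After the contraction: ester to aldehyde, Felkin–Anh addition of the aryl B Grignard reagent to set C7, then hydrogenolysis of both benzyl ethers.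
- Before it: the (S)-3-benzylated tetrahydropyran-4-one comes from RAMP-hydrazone alkylation of tetrahydropyran-4-one with the vanillin-derived benzyl bromide, followed by kinetic trifluoroacetylation and diazo transfer at C5.
- Ring order: only the tetrahydrofuran is made, by contraction of the purchased pyranone ring; both aryl rings are bought.

Key step: step 8

Assumption: the trans arrangement of the ester and benzyl branches on the tetrahydrofuran is taken as the thermodynamically preferred one, as is usual for 3,4-disubstituted five-membered rings; the C=N geometry of the hydrazones is left undefined because it is lost on hydrolysis.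

**Route**

Step 1
Reactants: 1 vanillin (4-hydroxy-3-methoxybenzaldehyde)
Product: 2 4-(benzyloxy)-3-methoxybenzaldehyde
Conditions: BnBr, K2CO3, DMF, 60 °C
Reagents that add atoms: benzyl bromide, BrCc1ccccc1
Why: Williamson ether synthesis on the phenoxide protects the ring A phenol as a benzyl ether that should survive all later basic, hydride and photochemical steps.

Step 2
Reactants: 2 4-(benzyloxy)-3-methoxybenzaldehyde
Product: 3 [4-(benzyloxy)-3-methoxyphenyl]methanol
Conditions: NaBH4, MeOH, 0 °C
Reagents that add atoms: none
Why: Borohydride reduction of an aryl aldehyde to the benzylic alcohol, with no other reducible group present.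

Step 3
Reactants: 3 [4-(benzyloxy)-3-methoxyphenyl]methanol
Product: 4 1-(benzyloxy)-4-(bromomethyl)-2-methoxybenzene
Conditions: PBr3, Et2O, 0 °C; used at once
Reagents that add atoms: phosphorus tribromide, BrP(Br)Br
Why: Alcohol-to-bromide substitution through the phosphite ester, which is fast at an electron-rich benzylic carbon.

Step 4
Reactants: 5 tetrahydro-4H-pyran-4-one; 6 RAMP, (R)-1-amino-2-(methoxymethyl)pyrrolidine
Product: 7 RAMP hydrazone of 5, (2R)-2-(methoxymethyl)-N-(oxan-4-ylidene)pyrrolidin-1-amine
Conditions: neat, 60 °C, 4 Å sieves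
Reagents that add atoms: none
Why: Hydrazone condensation with loss of water; the ketone is symmetric, so only one hydrazone can form.

Step 5
Reactants: 7 RAMP hydrazone of 5; 4 1-(benzyloxy)-4-(bromomethyl)-2-methoxybenzene
Product: 9 benzylated RAMP hydrazone (2R)-N-{(3R)-3-[4-(benzyloxy)-3-methoxybenzyl]oxan-4-ylidene}-2-(methoxymethyl)pyrrolidin-1-amine (3R by CIP in the hydrazone; the same spatial arrangement is 3S in ketone 10), via lithium azaenolate 8 (not isolated)
Conditions: t-BuLi, THF, −78 °C; then 4, −100 °C → −78 °C
Reagents that add atoms: tert-butyllithium, [Li]C(C)(C)C (lithium, present only in intermediate 8)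
Why: Enders SAMP/RAMP hydrazone alkylation: the lithium azaenolate, with lithium held by the methoxymethyl arm, is benzylated from its open face, and the sense established for this auxiliary family (SAMP leads to (R)-2-methylcyclohexanone) translates for RAMP into the C8' arrangement that is 3S in ketone 10; deprotonation at −78 °C should keep beta-elimination of the ring oxygen slow.

Step 6
Reactants: 9 benzylated RAMP hydrazone
Product: 10 (3S)-3-[4-(benzyloxy)-3-methoxybenzyl]tetrahydro-4H-pyran-4-one
Conditions: sat. aq. (CO2H)2, Et2O, rt
Reagents that add atoms: water, O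
Why: Two-phase hydrazone hydrolysis with oxalic acid should regenerate the ketone under conditions too mild to enolise the new alpha stereocentre, while RAMP passes into the aqueous phase as its oxalate for recovery.

Step 7
Reactants: 10 (3S)-3-[4-(benzyloxy)-3-methoxybenzyl]tetrahydro-4H-pyran-4-one
Product: 13 (3S)-3-[4-(benzyloxy)-3-methoxybenzyl]-5-diazotetrahydro-4H-pyran-4-one, via lithium enolate 11 (not isolated), via trifluoroacetyl ketone 12 (not isolated)
Conditions: LiN(SiMe3)2, THF, −78 °C; CF3CO2CH2CF3, −78 °C; then 4-acetamidobenzenesulfonyl azide, Et3N, H2O (1 equiv), MeCN, rt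
Reagents that add atoms: 4-acetamidobenzenesulfonyl azide, CC(=O)Nc1ccc(cc1)S(=O)(=O)N=[N+]=[N-] (the two diazo nitrogens); lithium bis(trimethylsilyl)amide, [Li]N([Si](C)(C)C)[Si](C)(C)C (lithium, in 11 only); 2,2,2-trifluoroethyl trifluoroacetate, FC(F)(F)COC(=O)C(F)(F)F (trifluoroacetyl group, in 12 only)
Why: Deacylative Regitz diazo transfer after kinetic activation: the hindered amide base removes a proton from the unsubstituted C5 methylene rather than from the benzylated C3–H, Claisen-type trifluoroacetylation marks that carbon, and the sulfonyl azide then delivers N2 with loss of the trifluoroacetyl group, the C8' hydrogen being gamma to the diketonate and therefore not acidic during the transfer.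

Step 8
Reactants: 13 (3S)-3-[4-(benzyloxy)-3-methoxybenzyl]-5-diazotetrahydro-4H-pyran-4-one
Product: 16 methyl (3R,4R)-4-[4-(benzyloxy)-3-methoxybenzyl]oxolane-3-carboxylate (trans ester; C8' is now 4R only because the CIP priorities change), via ketene 14 (not isolated), via cis ester 15 (not isolated)
Conditions: hν (365 nm LED, or Hg lamp through Pyrex, λ > 300 nm), degassed MeOH, 0 °C; then NaOMe (0.5 equiv), MeOH, rt
Reagents that add atoms: methanol, CO
Why: Excitation of the s-cis-locked cyclic diazo ketone expels N2 while the C7–C8' bond, anti-periplanar to the leaving nitrogen, shifts to the diazo carbon C8 (photochemical Wolff rearrangement), giving ketene 14, which methanol captures as the ester. The closest known reaction type is the photochemical ring contraction of 2-diazocycloalkanones (2-diazocyclohexanone to methyl cyclopentanecarboxylate) and of their oxygen-heterocyclic analogues. The tetrahydrofuran is not closed by a cyclisation but by contraction: the bond C8'–C7 is exchanged for C8'–C8 in a 1,2-shift, so the six-membered ring loses C7, which becomes the exocyclic ester carbon. C8' migrates with retention and is no longer alpha to a carbonyl afterwards, so the configuration installed in step 5 is carried over, whereas C8 is set under thermodynamic control when methoxide equilibrates cis ester 15 to trans ester 16, with the two branches on opposite faces of the ring. The step needs the concerted shift to outrun free-carbene chemistry (1,2-hydride shift from C9–H, O–H insertion into methanol), which the fixed s-cis geometry and long-wavelength light absorbed by the diazo ketone but not by the aryl ethers should secure. During the equilibration the endocyclic C9–O bond lies close to the nodal plane of the ester enolate, so beta-elimination of the ring oxygen should remain slow.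

Step 9
Reactants: 16 methyl (3R,4R)-4-[4-(benzyloxy)-3-methoxybenzyl]oxolane-3-carboxylate
Product: 17 {(3S,4R)-4-[4-(benzyloxy)-3-methoxybenzyl]oxolan-3-yl}methanol (3S only through a CIP priority change; geometry unchanged)
Conditions: LiAlH4, THF, 0 °C
Reagents that add atoms: none
Why: Hydride reduction of the ester to the primary alcohol, which touches no stereocentre and leaves the aryl benzyl ether intact.

Step 10
Reactants: 17 {(3S,4R)-4-[4-(benzyloxy)-3-methoxybenzyl]oxolan-3-yl}methanol
Product: 18 (3R,4R)-4-[4-(benzyloxy)-3-methoxybenzyl]oxolane-3-carbaldehyde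
Conditions: Dess–Martin periodinane, CH2Cl2, 0 °C → rt
Reagents that add atoms: none
Why: Dess–Martin oxidation stops at the aldehyde under non-basic conditions, and C8 already has the thermodynamically preferred trans configuration, so any enolisation is harmless.

Step 11
Reactants: 19 4-bromo-2-methoxyphenol
Product: 20 1-(benzyloxy)-4-bromo-2-methoxybenzene
Conditions: BnBr, K2CO3, DMF, 60 °C
Reagents that add atoms: benzyl bromide, BrCc1ccccc1
Why: Williamson ether synthesis masks the acidic phenol of ring B so that the aryl bromide can be turned into a Grignard reagent.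

Step 12
Reactants: 20 1-(benzyloxy)-4-bromo-2-methoxybenzene
Product: 21 [4-(benzyloxy)-3-methoxyphenyl]magnesium bromide (used as its THF solution)
Conditions: Mg turnings, I2 (cat.), THF, reflux → rt
Reagents that add atoms: magnesium, [Mg]
Why: Grignard formation by insertion of magnesium into the aryl C–Br bond, to which the aryl ethers are inert.

Step 13
Reactants: 18 (3R,4R)-4-[4-(benzyloxy)-3-methoxybenzyl]oxolane-3-carbaldehyde; 21 [4-(benzyloxy)-3-methoxyphenyl]magnesium bromide
Product: 22 (R)-[4-(benzyloxy)-3-methoxyphenyl]{(3R,4R)-4-[4-(benzyloxy)-3-methoxybenzyl]oxolan-3-yl}methanol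
Conditions: THF, −78 → 0 °C; aq. NH4Cl
Reagents that add atoms: none
Why: Grignard 1,2-addition under Felkin–Anh control: with the more substituted ring bond C8–C8' anti to the incoming aryl and C9 on the side of the carbonyl oxygen, attack should give the 7R carbinol, and a magnesium chelate between the carbonyl and the ring oxygen would expose the same face.

Step 14
Reactants: 22 (R)-[4-(benzyloxy)-3-methoxyphenyl]{(3R,4R)-4-[4-(benzyloxy)-3-methoxybenzyl]oxolan-3-yl}methanol
Product: 23 4-[(R)-hydroxy{(3R,4R)-4-[(4-hydroxy-3-methoxyphenyl)methyl]oxolan-3-yl}methyl]-2-methoxyphenol (CNP0234428.1)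
Conditions: H2 (1 atm), Pd/C, EtOAc, rt; stopped when both benzyl ethers are consumed
Reagents that add atoms: none
Why: Catalytic hydrogenolysis of the two aryl benzyl ethers, which under neutral acid-free conditions should be much faster than hydrogenolysis of the free benzylic C7–OH.

**Compound list**
1 | vanillin | COc1cc(C=O)ccc1O | starting material
2 | 4-(benzyloxy)-3-methoxybenzaldehyde | COc1cc(C=O)ccc1OCc1ccccc1 | intermediate
3 | [4-(benzyloxy)-3-methoxyphenyl]methanol | COc1cc(CO)ccc1OCc1ccccc1 | intermediate
4 | 1-(benzyloxy)-4-(bromomethyl)-2-methoxybenzene | COc1cc(CBr)ccc1OCc1ccccc1 | intermediate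
5 | tetrahydro-4H-pyran-4-one | O=C1CCOCC1 | starting material
6 | RAMP, (R)-1-amino-2-(methoxymethyl)pyrrolidine | COC[C@H]1CCCN1N | starting material (auxiliary, recovered in step 6)
7 | RAMP hydrazone of tetrahydropyran-4-one | COC[C@H]1CCCN1N=C1CCOCC1 | intermediate
8 | lithium azaenolate of 7 | [Li]N(N1CCC[C@@H]1COC)C1=CCOCC1 | intermediate (not isolated)
9 | benzylated RAMP hydrazone, (2R)-N-{(3R)-3-[4-(benzyloxy)-3-methoxybenzyl]oxan-4-ylidene}-2-(methoxymethyl)pyrrolidin-1-amine | COc1cc(C[C@H]2COCCC2=NN2CCC[C@@H]2COC)ccc1OCc1ccccc1 | intermediate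
10 | (3S)-3-[4-(benzyloxy)-3-methoxybenzyl]tetrahydro-4H-pyran-4-one | COc1cc(C[C@@H]2C(=O)CCOC2)ccc1OCc1ccccc1 | intermediate
11 | kinetic lithium enolate of 10 (C4=C5) | COc1cc(C[C@@H]2C(O[Li])=CCOC2)ccc1OCc1ccccc1 | intermediate (not isolated)
12 | (3S)-3-[4-(benzyloxy)-3-methoxybenzyl]-5-(trifluoroacetyl)tetrahydro-4H-pyran-4-one (largely enolised, C5 undefined) | COc1cc(C[C@@H]2C(=O)C(C(=O)C(F)(F)F)COC2)ccc1OCc1ccccc1 | intermediate (not isolated)
13 | (3S)-3-[4-(benzyloxy)-3-methoxybenzyl]-5-diazotetrahydro-4H-pyran-4-one | COc1cc(C[C@@H]2C(=O)C(=[N+]=[N-])COC2)ccc1OCc1ccccc1 | intermediate (key-step precursor)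
14 | ketene, {(4R)-4-[4-(benzyloxy)-3-methoxybenzyl]oxolan-3-ylidene}methanone | COc1cc(C[C@H]2COCC2=C=O)ccc1OCc1ccccc1 | intermediate (not isolated)
15 | methyl (3S,4R)-4-[4-(benzyloxy)-3-methoxybenzyl]oxolane-3-carboxylate (cis ester) | COc1cc(C[C@H]2COC[C@H]2C(=O)OC)ccc1OCc1ccccc1 | intermediate (not isolated)
16 | methyl (3R,4R)-4-[4-(benzyloxy)-3-methoxybenzyl]oxolane-3-carboxylate (trans ester) | COc1cc(C[C@H]2COC[C@@H]2C(=O)OC)ccc1OCc1ccccc1 | intermediate (key-step product)
17 | {(3S,4R)-4-[4-(benzyloxy)-3-methoxybenzyl]oxolan-3-yl}methanol | COc1cc(C[C@H]2COC[C@@H]2CO)ccc1OCc1ccccc1 | intermediate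
18 | (3R,4R)-4-[4-(benzyloxy)-3-methoxybenzyl]oxolane-3-carbaldehyde | COc1cc(C[C@H]2COC[C@@H]2C=O)ccc1OCc1ccccc1 | intermediate
19 | 4-bromo-2-methoxyphenol | COc1cc(Br)ccc1O | starting material
20 | 1-(benzyloxy)-4-bromo-2-methoxybenzene | COc1cc(Br)ccc1OCc1ccccc1 | intermediate
21 | [4-(benzyloxy)-3-methoxyphenyl]magnesium bromide | COc1cc([Mg]Br)ccc1OCc1ccccc1 | intermediate (used in solution)
22 | (R)-[4-(benzyloxy)-3-methoxyphenyl]{(3R,4R)-4-[4-(benzyloxy)-3-methoxybenzyl]oxolan-3-yl}methanol | COc1cc(C[C@H]2COC[C@@H]2[C@@H](O)c2ccc(OCc3ccccc3)c(OC)c2)ccc1OCc1ccccc1 | intermediate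
23 | 4-[(R)-hydroxy{(3R,4R)-4-[(4-hydroxy-3-methoxyphenyl)methyl]oxolan-3-yl}methyl]-2-methoxyphenol | COc1cc(C[C@H]2COC[C@@H]2[C@@H](O)c2ccc(O)c(OC)c2)ccc1O | target

**Totals**
Total step count: 14.
Longest linear sequence: 11 steps (vanillin through steps 1–3, 5–10, 13 and 14).

**Three steps most likely to fail**

1. Step 8 (key step).
- What may go wrong: the excited diazo ketone may react as a free carbene instead of rearranging. This would show as a 1,2-hydride shift from C9–H to the enone, O–H insertion into methanol, or attack on the electron-rich aryl ring A. Photodegradation of the aryl ethers and incomplete cis-to-trans equilibration are further risks.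
- Fallback: a carbene-free ring contraction that sets out from ketone 10 and comes back at ester 16. LiN(SiMe3)2 and TBSOTf (THF, −78 °C) should give the kinetic silyl enol ether F1. F1 adds to p-toluenesulfonyl azide (MeCN, 60 °C) and, with loss of N2 and the same 1,2-shift of C8' from C7 to C8, should give the ring-contracted O-silyl N-tosyl imidate F2. Methanol desilylates it to the N-tosyl amide F3. MeI and K2CO3 (DMF) give the N-methyl-N-tosyl amide F4, and NaOMe in MeOH displaces the activated sulfonamide and equilibrates C8, returning ester 16. This relies on the known ring contraction of cyclic enol ethers with sulfonyl azides (dipolar cycloaddition, then nitrogen loss with alkyl shift) and needs neither light nor a carbene.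

2. Step 13.
- What may go wrong: poor facial selectivity, because the two ring branches at C8 (C8' and C9) differ only moderately in size. Enolisation of the aldehyde by the basic Grignard reagent is a second risk.
- Fallback: acylation followed by catalyst-controlled reduction, setting out from ester 16 and coming back at carbinol 22. MeNH(OMe)·HCl and i-PrMgCl (THF, −20 °C) convert 16 into the Weinreb amide F5. Grignard reagent 21 then gives the aryl ketone F6. Corey–Bakshi–Shibata reduction with the (S)-2-methyl oxazaborolidine and BH3·SMe2 (THF, −20 °C), with the aryl group as the large substituent, should deliver the 7R alcohol 22 under reagent control, against the intrinsic Felkin preference of the ketone.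

3. Step 5.
- What may go wrong: erosion of enantiopurity or loss of material, through beta-elimination of the ring oxygen from the azaenolate, decomposition or ionisation of the labile bromide 4, or double alkylation. The enantiopurity of every later compound depends on this step.
- Fallback: condensation followed by asymmetric hydrogenation, setting out from ketone 5 and aldehyde 2 and coming back at ketone 10. Amine-catalysed aldol condensation (5 in excess, pyrrolidine cat., MeOH) should give the (E)-arylidene ketone F7. Asymmetric hydrogenation of the exocyclic enone C=C with [Ir(cod)(L)][B(C6H3(CF3)2)4] (L = tBu-PHOX; H2, CH2Cl2) then gives 10; this is a known route to 2-benzylcycloalkanones and 3-benzylchromanones, and it leaves the benzyl ether and the ketone intact. The ligand enantiomer that leads to (S)-10 would be fixed by comparison with material from step 6.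

**Further compounds**
F1 | step 8 | tert-butyl{[(5S)-5-[4-(benzyloxy)-3-methoxybenzyl]-5,6-dihydro-2H-pyran-4-yl]oxy}dimethylsilane | COc1cc(C[C@H]2COCC=C2O[Si](C)(C)C(C)(C)C)ccc1OCc1ccccc1
F2 | step 8 | tert-butyldimethylsilyl (4R)-4-[4-(benzyloxy)-3-methoxybenzyl]-N-tosyloxolane-3-carboximidate (C3 undefined) | COc1cc(C[C@H]2COCC2C(O[Si](C)(C)C(C)(C)C)=NS(=O)(=O)c2ccc(C)cc2)ccc1OCc1ccccc1
F3 | step 8 | (4R)-4-[4-(benzyloxy)-3-methoxybenzyl]-N-tosyloxolane-3-carboxamide (C3 undefined) | COc1cc(C[C@H]2COCC2C(=O)NS(=O)(=O)c2ccc(C)cc2)ccc1OCc1ccccc1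
F4 | step 8 | (4R)-4-[4-(benzyloxy)-3-methoxybenzyl]-N-methyl-N-tosyloxolane-3-carboxamide (C3 undefined) | COc1cc(C[C@H]2COCC2C(=O)N(C)S(=O)(=O)c2ccc(C)cc2)ccc1OCc1ccccc1
F5 | step 13 | (3R,4R)-4-[4-(benzyloxy)-3-methoxybenzyl]-N-methoxy-N-methyloxolane-3-carboxamide | COc1cc(C[C@H]2COC[C@@H]2C(=O)N(C)OC)ccc1OCc1ccccc1
F6 | step 13 | [4-(benzyloxy)-3-methoxyphenyl]{(3R,4R)-4-[4-(benzyloxy)-3-methoxybenzyl]oxolan-3-yl}methanone | COc1cc(C[C@H]2COC[C@@H]2C(=O)c2ccc(OCc3ccccc3)c(OC)c2)ccc1OCc1ccccc1
F7 | step 5 | (E)-3-[4-(benzyloxy)-3-methoxybenzylidene]tetrahydro-4H-pyran-4-one | COc1cc(/C=C2\COCCC2=O)ccc1OCc1ccccc1
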